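**Retrosynthetic overview**

1. Target 21 ⇐ removal of the O7 silyl group ⇐ catalytic enantioselective protonation at C3 of the C3=C4 silyl enol ether 19 (the only stereocenter, set late so that nothing can scramble it) ⇐ cross-metathesis (C8 allyl → prenyl).
2. Ring C ⇐ cationic formal [4+2] annulation: the aryloxymethyl cation on ring A (C4a=C8a–O1–C2+, from acetoxymethyl ether 8) plus siloxyalkyne 15 (C3≡C4–OSi, ring B on C3). C2–C3 and C4–C4a form in one operation and C4 arrives as the enol silane.
3. Enabling feature: the ether oxygen O1 sits on C8a next to the unsubstituted C4a, which is also para to the oxygen on C7, so the O1–CH2 cation is a 2-oxadiene with a nucleophilic arene terminus; the α-aryl ketone C3–C4 is an aryl ynol at the alkyne oxidation level.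
4. Ring A ⇐ cyclohexane-1,3-dione (C8 allylation, silylation of one oxygen at the dione stage, dehydrogenation to the phenol); rings B and D ⇐ 4-bromophenol + isoprene, then Sonogashira coupling and acetylide oxidation.
5. Order of ring formation: ring D (dimethylpyran on ring B), ring A (by aromatization), ring C (key step).

Key step: step 9

Assumption: the sense of induction of the chiral acid in step 11 is assigned by analogy only; the catalyst antipode that protonates C3 to give the (3R) ketone is to be used (both antipodes are accessible), and the (S) label written below is provisional.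

**Route**

Step 1
Reactants: 1 cyclohexane-1,3-dione
Product: 2 2-allylcyclohexane-1,3-dione
Conditions: allyl acetate (0.8 equiv), Pd(PPh3)4 (1 mol %), DBU (1 equiv), toluene, 80 °C
Reagents that add atoms: allyl acetate, CC(=O)OCC=C
Why: Tsuji–Trost allylation, in which the soft dione enolate attacks the π-allyl complex of divalent palladium at carbon and any O-allyl enol ether re-ionizes and funnels to the C-allyl product, the excess of dione suppressing double allylation.

Step 2
Reactants: 2 2-allylcyclohexane-1,3-dione
Product: 3 2-allyl-3-[(tert-butyldimethylsilyl)oxy]cyclohex-2-en-1-one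
Conditions: TBSCl, Et3N, DMAP (cat.), CH2Cl2, 0 °C → rt; non-aqueous work-up
Reagents that add atoms: tert-butyldimethylsilyl chloride (TBSCl), CC(C)(C)[Si](C)(C)Cl
Why: O-silylation of the enol of a 2-substituted 1,3-dione can occur only once, so the oxygen that becomes O7 (silylated) and the one that becomes O1 (still a ketone) are told apart without a statistical protection.

Step 3
Reactants: 3 2-allyl-3-[(tert-butyldimethylsilyl)oxy]cyclohex-2-en-1-one
Product: 7 2-allyl-3-[(tert-butyldimethylsilyl)oxy]phenol, via selenide 4 (not isolated), via selenoxide 5 (not isolated), via dienone 6 (not isolated)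
Conditions: LDA (LiN(i-Pr)2), THF, −78 °C; PhSeCl, −78 °C; then mCPBA, CH2Cl2, −78 °C; i-Pr2NH, −78 °C → rt
Reagents that add atoms: none
Why: Kinetic deprotonation at the α' carbon of the vinylogous silyl ester, selenenylation, oxidation at selenium and selenoxide syn-elimination should give the cross-conjugated cyclohexa-2,5-dienone, which tautomerizes to the phenol (dehydrogenative aromatization of a cyclohexenone).

Step 4
Reactants: 7 2-allyl-3-[(tert-butyldimethylsilyl)oxy]phenol
Product: 8 {2-allyl-3-[(tert-butyldimethylsilyl)oxy]phenoxy}methyl acetate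
Conditions: NaH, DMF, 0 °C; BrCH2OAc, 0 °C → rt
Reagents that add atoms: bromomethyl acetate, CC(=O)OCBr
Why: Williamson O-alkylation of the sodium phenoxide by a highly reactive α-halo ether-type electrophile places C2 on O1 as a latent aryloxymethyl cation (acyloxymethyl ether formation).

Step 5
Reactants: 9 4-bromophenol
Product: 10 6-bromo-2,2-dimethylchroman
Conditions: isoprene (2 equiv), AgOTf (5 mol %), ClCH2CH2Cl, rt
Reagents that add atoms: isoprene, C=CC(C)=C
Why: Friedel–Crafts ortho-prenylation of the phenol followed by Markovnikov hydroalkoxylation of the prenyl double bond should close the dimethylpyran ring, the para bromine leaving only the two equivalent ortho positions open.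

Step 6
Reactants: 10 6-bromo-2,2-dimethylchroman
Product: 11 [(2,2-dimethylchroman-6-yl)ethynyl]trimethylsilane
Conditions: ethynyltrimethylsilane, PdCl2(PPh3)2 (3 mol %), CuI (3 mol %), PPh3 (6 mol %), Et3N, 80 °C (sealed tube)
Reagents that add atoms: ethynyltrimethylsilane, C#C[Si](C)(C)C
Why: Sonogashira coupling of an aryl bromide and a terminal alkyne.

Step 7
Reactants: 11 [(2,2-dimethylchroman-6-yl)ethynyl]trimethylsilane
Product: 12 6-ethynyl-2,2-dimethylchroman
Conditions: K2CO3 (cat.), MeOH, rt
Reagents that add atoms: none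
Why: Base-catalysed methanolysis of the alkynyl–silicon bond.

Step 8
Reactants: 12 6-ethynyl-2,2-dimethylchroman
Product: 15 2,2-dimethyl-6-{[(triisopropylsilyl)oxy]ethynyl}chroman, via lithium acetylide 13 (not isolated), via lithium ynolate 14 (not isolated)
Conditions: n-BuLi, THF, −78 °C; LiOOt-Bu (from t-BuOOH and LiN(SiMe3)2, THF, −78 °C), −78 → 0 °C; TIPSOTf, −78 → 0 °C; used freshly
Reagents that add atoms: tert-butyl hydroperoxide, CC(C)(C)OO; triisopropylsilyl trifluoromethanesulfonate (TIPSOTf), CC(C)[Si](OS(=O)(=O)C(F)(F)F)(C(C)C)C(C)C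
Why: Oxidation of the lithium acetylide by lithium tert-butyl peroxide gives the ynolate, which the bulky silyl triflate traps on oxygen (the standard preparation of siloxyalkynes from terminal alkynes).

Step 9
Reactants: 8 {2-allyl-3-[(tert-butyldimethylsilyl)oxy]phenoxy}methyl acetate; 15 2,2-dimethyl-6-{[(triisopropylsilyl)oxy]ethynyl}chroman
Product: 18 8-allyl-7-[(tert-butyldimethylsilyl)oxy]-3-(2,2-dimethylchroman-6-yl)-4-[(triisopropylsilyl)oxy]-2H-chromene, via aryloxymethyl cation 16 (not isolated), via silyl ketenium ion 17 (not isolated)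
Conditions: 8 (1.0 equiv), 15 (1.3 equiv), 2,6-di-tert-butyl-4-methylpyridine (1.5 equiv), TMSOTf (1.1 equiv, added last), CH2Cl2 (0.1 M), −78 → −40 °C; Et3N quench
Reagents that add atoms: none
Why: Proposed new method: TMSOTf silylates the acetate of 8 and ionizes it to the aryloxymethyl cation 16, the aryl-bearing β-carbon of siloxyalkyne 15 adds to it (C2–C3) to give the silyl ketenium ion 17, and C4a of ring A attacks the ketenium carbon (C4–C4a), the hindered pyridine taking the proton and leaving the C3=C4 silyl enol ether. The closest known reaction types are the oxa-Povarov reaction (formal [4+2] of aryl oxocarbenium ions and alkenes to chromans), the addition of acetal-derived oxocarbenium ions to siloxyalkynes and the Friedel–Crafts capture of silyl ketenium ions by tethered arenes to cyclic enol silanes; using a siloxyalkyne as the two-carbon partner of an aryloxymethyl cation is new. Ring C closes in a 6-exo-dig Friedel–Crafts mode: the arene attacks the sp carbon of the ketenium ion, the C=O π bond that is used up lies outside the new ring and C3=C4 stays inside it. No stereocenter is formed, since C3 stays trigonal; it is set in step 11. The regiochemistry at the alkyne is dictated by the siloxy oxygen (only the carbon that carries ring B is nucleophilic) and the site on ring A by the tether, because C4a is the only position that O1–C2–C3 can reach and it is ortho to O1 and para to the silyl ether oxygen on C7. The step needs the cation to be taken by the alkyne and not by the C8 side chain or a second arene, which is secured by carrying the weakly nucleophilic allyl group in place of prenyl (a prenyl double bond would close a six-membered ring onto C2), by the excess of the far more nucleophilic alkyne, and by the base, which keeps triflic acid away from alkyne and product.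

Step 10
Reactants: 18 8-allyl-7-[(tert-butyldimethylsilyl)oxy]-3-(2,2-dimethylchroman-6-yl)-4-[(triisopropylsilyl)oxy]-2H-chromene
Product: 19 7-[(tert-butyldimethylsilyl)oxy]-3-(2,2-dimethylchroman-6-yl)-8-(3-methylbut-2-en-1-yl)-4-[(triisopropylsilyl)oxy]-2H-chromene
Conditions: 2-methyl-2-butene (large excess, co-solvent), second-generation Grubbs catalyst RuCl2(=CHPh)(H2IMes)(PCy3) (5 mol %), CH2Cl2, 40 °C (sealed)
Reagents that add atoms: 2-methyl-2-butene, CC=C(C)C
Why: Olefin cross-metathesis of a terminal allyl arene and a trisubstituted alkene exchanges =CH2 for =CMe2 and releases propene, the tetrasubstituted enol ether double bond being inert to the ruthenium carbene.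

Step 11
Reactants: 19 7-[(tert-butyldimethylsilyl)oxy]-3-(2,2-dimethylchroman-6-yl)-8-(3-methylbut-2-en-1-yl)-4-[(triisopropylsilyl)oxy]-2H-chromene
Product: 20 (3R)-7-[(tert-butyldimethylsilyl)oxy]-3-(2,2-dimethylchroman-6-yl)-8-(3-methylbut-2-en-1-yl)chroman-4-one
Conditions: (S)-3,3'-bis(2,4,6-triisopropylphenyl)-BINOL N-triflyl thiophosphoramide (10 mol %), PhOH (1.5 equiv), toluene, 0 °C → rt
Reagents that add atoms: none
Why: Chiral Brønsted acid-catalysed enantioselective protonation of the silyl enol ether of a 2-aryl cyclic ketone, with an achiral phenol as stoichiometric proton source: C3 is protonated inside the chiral ion pair on the face selected by the catalyst pocket (catalyst control), the silyl group passes to phenol, and the (3R) centre arises under acidic, non-enolizing conditions in which phenol alone should not attack the hindered enol silane.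

Step 12
Reactants: 20 (3R)-7-[(tert-butyldimethylsilyl)oxy]-3-(2,2-dimethylchroman-6-yl)-8-(3-methylbut-2-en-1-yl)chroman-4-one
Product: 21 (3R)-3-(2,2-dimethylchroman-6-yl)-7-hydroxy-8-(3-methylbut-2-en-1-yl)chroman-4-one (target)
Conditions: KHF2 (2 equiv), MeOH, 0 °C → rt
Reagents that add atoms: none
Why: Bifluoride cleaves the aryl silyl ether, made labile by the para carbonyl, under weakly acidic conditions free of alkoxide or naked fluoride, so the C3–H centre next to the ketone should not be enolized and the prenyl group is untouched.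

**Compound list**

1 | cyclohexane-1,3-dione | O=C1CCCC(=O)C1 | starting material
2 | 2-allylcyclohexane-1,3-dione | C=CCC1C(=O)CCCC1=O | intermediate
3 | 2-allyl-3-[(tert-butyldimethylsilyl)oxy]cyclohex-2-en-1-one | C=CCC1=C(O[Si](C)(C)C(C)(C)C)CCCC1=O | intermediate
4 | 2-allyl-3-[(tert-butyldimethylsilyl)oxy]-6-(phenylselanyl)cyclohex-2-en-1-one (racemic, not isolated) | C=CCC1=C(O[Si](C)(C)C(C)(C)C)CCC([Se]c2ccccc2)C1=O | intermediate
5 | 2-allyl-6-(benzeneseleninyl)-3-[(tert-butyldimethylsilyl)oxy]cyclohex-2-en-1-one (stereoisomer mixture, not isolated) | C=CCC1=C(O[Si](C)(C)C(C)(C)C)CCC([Se](=O)c2ccccc2)C1=O | intermediate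
6 | 2-allyl-3-[(tert-butyldimethylsilyl)oxy]cyclohexa-2,5-dien-1-one (not isolated) | C=CCC1=C(O[Si](C)(C)C(C)(C)C)CC=CC1=O | intermediate
7 | 2-allyl-3-[(tert-butyldimethylsilyl)oxy]phenol | C=CCc1c(O)cccc1O[Si](C)(C)C(C)(C)C | intermediate
8 | {2-allyl-3-[(tert-butyldimethylsilyl)oxy]phenoxy}methyl acetate | CC(=O)OCOc1cccc(O[Si](C)(C)C(C)(C)C)c1CC=C | intermediate
9 | 4-bromophenol | Oc1ccc(Br)cc1 | starting material
10 | 6-bromo-2,2-dimethylchroman | CC1(C)CCc2cc(Br)ccc2O1 | intermediate
11 | [(2,2-dimethylchroman-6-yl)ethynyl]trimethylsilane | CC1(C)CCc2cc(C#C[Si](C)(C)C)ccc2O1 | intermediate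
12 | 6-ethynyl-2,2-dimethylchroman | CC1(C)CCc2cc(C#C)ccc2O1 | intermediate
13 | lithium (2,2-dimethylchroman-6-yl)acetylide (not isolated) | [Li]C#Cc1ccc2OC(C)(C)CCc2c1 | intermediate
14 | lithium 2-(2,2-dimethylchroman-6-yl)ethynolate (not isolated) | [Li]OC#Cc1ccc2OC(C)(C)CCc2c1 | intermediate
15 | 2,2-dimethyl-6-{[(triisopropylsilyl)oxy]ethynyl}chroman | CC(C)[Si](OC#Cc1ccc2OC(C)(C)CCc2c1)(C(C)C)C(C)C | intermediate
16 | {2-allyl-3-[(tert-butyldimethylsilyl)oxy]phenyl}(methylidene)oxonium triflate (aryloxymethyl cation, not isolated) | C=[O+]c1cccc(O[Si](C)(C)C(C)(C)C)c1CC=C.[O-]S(=O)(=O)C(F)(F)F | intermediate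
17 | O-triisopropylsilyl ketenium triflate carrying the 2,2-dimethylchroman-6-yl and aryloxymethyl groups on the terminal carbon (not isolated) | CC(C)[Si](C(C)C)(C(C)C)[O+]=C=C(COc1cccc(O[Si](C)(C)C(C)(C)C)c1CC=C)c1ccc2OC(C)(C)CCc2c1.[O-]S(=O)(=O)C(F)(F)F | intermediate
18 | 8-allyl-7-[(tert-butyldimethylsilyl)oxy]-3-(2,2-dimethylchroman-6-yl)-4-[(triisopropylsilyl)oxy]-2H-chromene | C=CCc1c(O[Si](C)(C)C(C)(C)C)ccc2c1OCC(c1ccc3c(c1)CCC(C)(C)O3)=C2O[Si](C(C)C)(C(C)C)C(C)C | intermediate
19 | 7-[(tert-butyldimethylsilyl)oxy]-3-(2,2-dimethylchroman-6-yl)-8-(3-methylbut-2-en-1-yl)-4-[(triisopropylsilyl)oxy]-2H-chromene | CC(C)=CCc1c(O[Si](C)(C)C(C)(C)C)ccc2c1OCC(c1ccc3c(c1)CCC(C)(C)O3)=C2O[Si](C(C)C)(C(C)C)C(C)C | intermediate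
20 | (3R)-7-[(tert-butyldimethylsilyl)oxy]-3-(2,2-dimethylchroman-6-yl)-8-(3-methylbut-2-en-1-yl)chroman-4-one | CC(C)=CCc1c(O[Si](C)(C)C(C)(C)C)ccc2c1OC[C@@H](c1ccc3c(c1)CCC(C)(C)O3)C2=O | intermediate
21 | (3R)-3-(2,2-dimethylchroman-6-yl)-7-hydroxy-8-(3-methylbut-2-en-1-yl)chroman-4-one | CC(C)=CCc1c(O)ccc2c1OC[C@@H](c1ccc3c(c1)CCC(C)(C)O3)C2=O | target

**Step count**

Total: 12 steps. Longest linear sequence: 8 steps (steps 1–4 or steps 5–8, then steps 9–12).

**Steps most likely to fail**

1. Step 9 (proposed new method).
 - What may go wrong: the aryloxymethyl cation may be consumed by Friedel–Crafts attack on a second arene or by the allyl group before the alkyne adds. The ketenium ion may be intercepted by triflate or acetate instead of closing ring C. The product enol silane may be alkylated a second time at C3.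
 - Fallback (known chemistry, the two bonds made one after the other), setting out from 10 and 8 and returning at 18: palladium-catalysed α-arylation of the lithium enolate of tert-butyl acetate with bromide 10 (LiN(SiMe3)2, Pd(dba)2, P(t-Bu)3, toluene, rt) should give tert-butyl (2,2-dimethylchroman-6-yl)acetate F1. Enolization and O-silylation (LDA, TMSCl, THF, −78 °C) should give its trimethylsilyl ketene acetal F2. Mukaiyama-type aryloxymethylation of F2 with acetoxymethyl ether 8 (TMSOTf cat., CH2Cl2, −78 °C) forms C2–C3 and should give racemic tert-butyl 3-{2-allyl-3-[(tert-butyldimethylsilyl)oxy]phenoxy}-2-(2,2-dimethylchroman-6-yl)propanoate F3. Ester cleavage and intramolecular Friedel–Crafts acylation through the mixed trifluoroacetic anhydride (TFA then TFAA, CH2Cl2, 0 °C → rt) forms C4–C4a and should give racemic 8-allyl-7-[(tert-butyldimethylsilyl)oxy]-3-(2,2-dimethylchroman-6-yl)chroman-4-one F4. Soft enolization toward C3, the only enolizable side (TIPSOTf, Et3N, CH2Cl2, 0 °C), returns enol silane 18.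

2. Step 11.
 - What may go wrong: the hindered triisopropylsilyl group may make protonation and silyl transfer slow, so that conversion is incomplete or a less selective pathway takes over. Facial selectivity may be poor. The acid may trigger cyclization onto the prenyl double bond.
 - Fallback, setting out from 19 and returning at 20: hydrolysis of the enol ether only (TFA, wet CH2Cl2, 0 °C) should give racemic 7-[(tert-butyldimethylsilyl)oxy]-3-(2,2-dimethylchroman-6-yl)-8-(3-methylbut-2-en-1-yl)chroman-4-one F5. Asymmetric transfer hydrogenation under dynamic kinetic resolution (RuCl[(R,R)-TsDPEN](p-cymene), HCO2H/Et3N 5:2, EtOAc, 40 °C) is a known process for 3-arylchroman-4-ones. C3 epimerizes under the amine buffer while one enantiomer is reduced, which should give the cis alcohol (3R,4R)-7-[(tert-butyldimethylsilyl)oxy]-3-(2,2-dimethylchroman-6-yl)-8-(3-methylbut-2-en-1-yl)chroman-4-ol F6, the 4R sense being assigned by analogy to aryl alkyl ketones. Oxidation of the benzylic alcohol under buffered, base-free conditions (Dess–Martin periodinane, NaHCO3, CH2Cl2, 0 °C) returns ketone 20 with the C3 configuration kept.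

3. Step 12.
 - What may go wrong: partial enolization at C3 during desilylation would erode the enantiomeric purity, or cleavage of the aryl silyl ether may be incomplete.
 - Fallback (order of events reversed so that the stereocenter is formed last), setting out from 19 and returning at 21: selective cleavage of the phenolic silyl ether while C3 is still trigonal (Cs2CO3, DMF–H2O 10:1, rt; the hindered enol silane is expected to persist) should give 3-(2,2-dimethylchroman-6-yl)-8-(3-methylbut-2-en-1-yl)-4-[(triisopropylsilyl)oxy]-2H-chromen-7-ol F7. The enantioselective protonation of step 11, run on F7 with a larger excess of phenol (3 equiv) as silyl acceptor, should then deliver target 21 directly.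

**Further compounds**

F1 | step 9 | tert-butyl (2,2-dimethylchroman-6-yl)acetate | CC(C)(C)OC(=O)Cc1ccc2OC(C)(C)CCc2c1
F2 | step 9 | tert-butyl trimethylsilyl ketene acetal of F1 | CC(C)(C)OC(O[Si](C)(C)C)=Cc1ccc2OC(C)(C)CCc2c1
F3 | step 9 | racemic tert-butyl 3-{2-allyl-3-[(tert-butyldimethylsilyl)oxy]phenoxy}-2-(2,2-dimethylchroman-6-yl)propanoate | CC(C)(C)OC(=O)C(COc1cccc(O[Si](C)(C)C(C)(C)C)c1CC=C)c1ccc2OC(C)(C)CCc2c1
F4 | step 9 | racemic 8-allyl-7-[(tert-butyldimethylsilyl)oxy]-3-(2,2-dimethylchroman-6-yl)chroman-4-one | C=CCc1c(O[Si](C)(C)C(C)(C)C)ccc2c1OCC(c1ccc3c(c1)CCC(C)(C)O3)C2=O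
F5 | step 11 | racemic 7-[(tert-butyldimethylsilyl)oxy]-3-(2,2-dimethylchroman-6-yl)-8-(3-methylbut-2-en-1-yl)chroman-4-one | CC(C)=CCc1c(O[Si](C)(C)C(C)(C)C)ccc2c1OCC(c1ccc3c(c1)CCC(C)(C)O3)C2=O
F6 | step 11 | (3R,4R)-7-[(tert-butyldimethylsilyl)oxy]-3-(2,2-dimethylchroman-6-yl)-8-(3-methylbut-2-en-1-yl)chroman-4-ol | CC(C)=CCc1c(O[Si](C)(C)C(C)(C)C)ccc2c1OC[C@@H](c1ccc3c(c1)CCC(C)(C)O3)[C@H]2O
F7 | step 12 | 3-(2,2-dimethylchroman-6-yl)-8-(3-methylbut-2-en-1-yl)-4-[(triisopropylsilyl)oxy]-2H-chromen-7-ol | CC(C)=CCc1c(O)ccc2c1OCC(c1ccc3c(c1)CCC(C)(C)O3)=C2O[Si](C(C)C)(C(C)C)C(C)C
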